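**Assumptions**
- The target has no stereocenters (the tertiary carbinol carries two methyls), so there is no enantiomer to set and nothing to scramble.
- I assume the ring closure in Step 3 favors the phenol OH that is not flanked by the prenyl group. This gives the 6-prenyl-5,7-dihydroxy pattern, and a minor 8-prenyl isomer would be removed chromatographically.

**Retrosynthesis**
1. The C3–aryl bond of the isoflavone comes from a Suzuki coupling of 3-iodochromone 7 with arylboronate 14.
2. Chromone 7 comes from enaminone formation and I2 cyclization on 3-prenylphloroacetophenone (3). Compound 3 comes from mono-C-prenylation of phloroacetophenone (1), which is symmetric, so the prenyl position is unambiguous.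
3. Boronate 14 comes from the Miyaura borylation of aryl bromide 12. Compound 12 comes from para-bromination of phenol 10, which is made by opening dihydrocoumarin (8) with excess MeMgBr to install the tertiary alcohol in one step.
4. The pyranone ring is formed in Step 3, after the prenyl group is in place. The only free phenols are the three A-ring OH groups, so no acid-labile protecting groups are needed. The acid-sensitive prenyl phenol and tertiary alcohol are never exposed to acid deprotection.

## Route

**Step 1**
Reactants: 1 (2,4,6-trihydroxyacetophenone), 2 (prenyl bromide)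
Product: 3, 1-[2,4,6-trihydroxy-3-(3-methylbut-2-en-1-yl)phenyl]ethan-1-one
Conditions: 2 (1.0 equiv), KOH (2 equiv), H2O/MeOH, 0 °C → rt, 12 h
Reagents that add atoms: prenyl bromide, CC(C)=CCBr
Why: Phloroglucinol-type phenoxides are C-alkylated at the carbon flanked by two OH groups, and 1 is symmetric, so only one mono-prenyl isomer exists (C-alkylation by SN2).

**Step 2**
Reactants: 3, 4 (N,N-dimethylformamide dimethyl acetal)
Product: 5, (E)-3-(dimethylamino)-1-[2,4,6-trihydroxy-3-prenylphenyl]prop-2-en-1-one
Conditions: 4 (3 equiv), toluene, 80 °C, 4 h
Reagents that add atoms: DMF-DMA, CN(C)C(OC)OC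
Why: The acetyl methyl group condenses with the amide acetal to give the push-pull enaminone (Bredereck-type condensation), and the phenols are tolerated under these mild conditions.

**Step 3**
Reactants: 5, 6 (iodine)
Product: 7, 5,7-dihydroxy-3-iodo-6-(3-methylbut-2-en-1-yl)-4H-chromen-4-one
Conditions: 6 (1.1 equiv), CH2Cl2, 0 °C → rt, 1 h; aq Na2S2O3 workup
Reagents that add atoms: I2, II
Why: I2 iodinates the enaminone α-carbon. The less hindered phenol (the one not flanked by the prenyl group) then adds to the iminium carbon and loses Me2NH, closing the pyranone. This puts the prenyl group between the 5-OH and 7-OH (iodine-mediated 3-iodochromone synthesis).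

**Step 4**
Reactants: 8 (3,4-dihydrocoumarin), 9 (methylmagnesium bromide)
Product: 10, 2-(3-hydroxy-3-methylbutyl)phenol
Conditions: 9 (3.5 equiv), THF, 0 °C → rt, 3 h; NH4Cl quench
Reagents that add atoms: MeMgBr, C[Mg]Br (two methyls are incorporated)
Why: The Grignard opens the lactone to a methyl ketone, then adds a second time to give the tertiary carbinol while releasing the phenoxide (double Grignard addition to a lactone).

**Step 5**
Reactants: 10, 11 (N-bromosuccinimide)
Product: 12, 4-bromo-2-(3-hydroxy-3-methylbutyl)phenol
Conditions: 11 (1.0 equiv), CH2Cl2, –20 → 0 °C, 1 h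
Reagents that add atoms: NBS, O=C1CCC(=O)N1Br
Why: The ortho position is blocked, so electrophilic bromination goes para to the OH (SEAr), and the tertiary alcohol is inert.

**Step 6**
Reactants: 12, 13 (bis(pinacolato)diboron)
Product: 14, 2-(3-hydroxy-3-methylbutyl)-4-(4,4,5,5-tetramethyl-1,3,2-dioxaborolan-2-yl)phenol
Conditions: 13 (1.3 equiv), Pd(dppf)Cl2 (5 mol%), KOAc (3 equiv), dioxane, 85 °C, 12 h
Reagents that add atoms: B2pin2, CC1(C)OB(OC1(C)C)B1OC(C)(C)C(C)(C)O1
Why: Miyaura borylation is chemoselective for Ar–Br and tolerates free phenol and tertiary alcohol.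

**Step 7**
Reactants: 7, 14
Product: 15, Coloratanin A (5,7-dihydroxy-6-prenyl-3-[4-hydroxy-3-(3-hydroxy-3-methylbutyl)phenyl]chromone)
Conditions: 14 (1.5 equiv), Pd(PPh3)4 (5 mol%), Na2CO3 (4 equiv), DME/H2O 4:1, 80 °C, 12 h, N2; mild acidic workup (pH ~5, citrate)
Reagents that add atoms: none (the aryl group comes from 14)
Why: Suzuki–Miyaura coupling joins the C3–I of the chromone to the aryl boronate, and a mild acidic workup avoids prenyl-phenol or carbinol cyclization. No stereocenter is formed.

**Final check:** 15 has a chromone with 5-OH, 7-OH, 6-prenyl, 8-H, 2-H and the 3-aryl group. The aryl group carries 4'-OH and 3'-CH2CH2C(CH3)2OH, matching the target SMILES. All atoms are accounted for in each step.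

## Compound list
1 | 2,4,6-trihydroxyacetophenone | CC(=O)c1c(O)cc(O)cc1O | starting material
2 | prenyl bromide | CC(C)=CCBr | starting material
3 | 3-prenyl-2,4,6-trihydroxyacetophenone | CC(=O)c1c(O)cc(O)c(CC=C(C)C)c1O | intermediate
4 | DMF-DMA | CN(C)C(OC)OC | starting material
5 | enaminone | CN(C)/C=C/C(=O)c1c(O)cc(O)c(CC=C(C)C)c1O | intermediate
6 | iodine | II | starting material
7 | 5,7-dihydroxy-3-iodo-6-prenylchromone | CC(C)=CCc1c(O)cc2occ(I)c(=O)c2c1O | intermediate
8 | 3,4-dihydrocoumarin | O=C1CCc2ccccc2O1 | starting material
9 | methylmagnesium bromide | C[Mg]Br | starting material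
10 | 2-(3-hydroxy-3-methylbutyl)phenol | CC(C)(O)CCc1ccccc1O | intermediate
11 | N-bromosuccinimide | O=C1CCC(=O)N1Br | starting material
12 | 4-bromo-2-(3-hydroxy-3-methylbutyl)phenol | CC(C)(O)CCc1cc(Br)ccc1O | intermediate
13 | bis(pinacolato)diboron | CC1(C)OB(OC1(C)C)B1OC(C)(C)C(C)(C)O1 | starting material
14 | aryl pinacol boronate | CC(C)(O)CCc1cc(B2OC(C)(C)C(C)(C)O2)ccc1O | intermediate
15 | Coloratanin A (achiral) | CC(C)=CCc1c(O)cc2occ(-c3ccc(O)c(CCC(C)(C)O)c3)c(=O)c2c1O | target

## Summary
Total steps: 7. Longest linear sequence: 4 steps (1→3→5→7→15, or 8→10→12→14→15).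

**Three steps most likely to fail**
1. **Step 3 (regioselective iodocyclization, and prenyl tolerance to I2).** The 8-prenyl isomer may form, and I2 may attack the prenyl alkene or the open ring CH.
 - Fallback: reverse the order. Build the symmetric 5,7-dihydroxy-3-iodochromone, Suzuki-couple it with 14, then install the prenyl group at C6 late by Lewis-acid C-alkylation with prenol, and separate the C6/C8 isomers.
2. **Step 1 (mono-C-prenylation).** Di-prenylation, O-prenylation and a yield of roughly 30–40% are all expected.
 - Fallback: iodinate 1 with NIS to the symmetric 3-iodo triol, then couple it with a prenyl–boron or prenyl–zinc reagent under Pd catalysis. This gives an α-selective C–C bond that does not depend on phenoxide alkylation selectivity.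
3. **Step 7 (Suzuki coupling on an unprotected polyphenol).** The 5,7-diphenoxide and the free B-ring phenol may poison the catalyst or lower the yield.
 - Fallback: protect the chromone 5,7-OH and the aryl bromide phenol as MOM ethers, couple, and remove them with a mild non-protic Lewis acid (MgBr2·OEt2/thiol) to spare the prenyl group and carbinol.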